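The earlier runs and the new flask come from a simulation from invented constants, and the scatter is random.

For whoever takes over the bench: at 96.0 h the south-west flask holds less D than the E spent, 78.9% against 100%, and that gap is what I reckon with.

the same everywhere: E 0.10 M; G 61 mM (held)

|  | L | temperature | remark | time |
|---|---|---|---|---|
| south-west | 0.10 mM | 20 °C | the very flask that is asked about, followed so far |  |
| east | 0.067 mM | 5 °C | run made earlier |  |
| flask | 0.10 mM | 20 °C |  | 4.0 d |

| run | time / h | D / % | E / % |
|---|---|---|---|
| south-west | 5.00 | 17.0 | 80.5 |
| south-west | 15.0 | 48.5 | 41.2 |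
| south-west | 25.0 | 61.9 | 21.0 |
| south-west | 40.0 | 72.9 | 7.1 |
| south-west | 60.0 | 77.4 | 1.5 |
| south-west | 72.0 | 80.2 | 1.4 |
| south-west | 96.0 | 78.9 | 0 |
| east | 1.00 | 2.0 | 99.2 |
| east | 3.00 | 4.3 | 97.3 |
| east | 6.00 | 7.0 | 93.2 |
| east | 8.00 | 10.7 | 88.4 |
| east | 12.0 | 15.7 | 80.9 |
| east | 15.0 | 19.2 | 77.0 |
| east | 20.0 | 25.7 | 70.6 |

(each reading ± 1 percentage point)

- D that was removed still counts
- at the start none of G is in solution
- additions bring no volume worth counting

- birch: at 4.0 d raise the temperature by 20 K, then wait 4.0 d
- larch: at 4.0 d take out 90% of the D then present, then wait 4.0 d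
- maple: change nothing and wait 4.0 d more
- cedar: at 4.0 d add L, 100% of the amount charged, then wait 4.0 d

1. D, in percent of the E first charged, at 4.0 d
2. what to do for the largest gain in D; "none" if nothing gains more than 2 percentage points (birch / larch / maple / cedar / none)
3. D present, with what was taken out counted in, in percent of the E first charged, after maple
4. D present, with what was taken out counted in, in percent of the E first charged, after cedar

With G held, E is the limiting reagent, so I write its balance. Over the south-west readings from 60.0 h on, D amounts to 79.6% of the E spent; I call this the D share, the fraction of spent E that arrives as D, which is a selectivity. Against each part lost elsewhere, that makes 3.90 parts of D.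

What will be in the flask? Between 25.0 h and 40.0 h E falls at 0.0723 h⁻¹, pseudo-first-order, and carried on to 4.0 d that leaves 0.124%. So I expect 79.5% D then, and 79.6% once that E is spent.

Don't touch it. D lies level within the scatter from 60.0 h on, so I count on no source but the remaining E, which is less than the margin of 2 percentage points.

The forecast says 79% at 4.0 d, 79.2% after maple, 79.2% after cedar, and none, since “Waiting or adding L therefore has nothing left to convert”.

The flask gives 79.5%, 79.6% after maple and 79.6% after cedar; the answer is none, with cedar gaining 0.1 points and maple 0.091 points.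

    G ⇌ J, rate k1*(csat - [J]) (kL = 0.0110 min⁻¹)
    E + J + L → L + D (k = 160 L² mol⁻² min⁻¹, Ea = 37.0 kJ mol⁻¹)
    E + J → X (k = 0.00410 L mol⁻¹ min⁻¹, Ea = 70.0 kJ mol⁻¹)
    (constants at 20 °C)

In this flask, E goes to D 3.9 times as fast as to X at 6.37 h, and 3.9 times as fast at 96.0 h. The two times show the same ratio, and I carry the D share of 79.6% on with it. L stands in the step to D and not in the step to X, so in the neighbour flask with 1.7 × 10⁻⁴ M of L my ratio becomes 6.63 and the D share 86.9%. That neighbour computes to 86.9% D and 13.1% X.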